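The nitrogen ring (ring B) of the tetrahydroisoquinoline is disconnected at C4–C4a and C1–N. The arene carbon C4a and the benzylic carbon C1 form a 1,3-pair on the benzo ring (ring A), matched with the three-atom N–C3–C4 unit of L-alaninol. In one operation an aryllithium carrying a masked ortho-acetyl group opens a Boc-protected cyclic sulfamidate at its CH2–O carbon (C4–C4a); the acid quench then unmasks amine and ketone, which condense to the C1=N bond of a 3,4-dihydroisoquinoline. N-Methylation and cis-selective hydride reduction set C1. A late ortho-metalation/Negishi coupling at C7 attaches the naphthalene, made by an aryne–furan cycloaddition.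

Key step: step 3

Assumption: the target SMILES fixes C1 (R) and C3 (S) but gives no configuration for the C7–naphthyl axis, so the axis is left uncontrolled; isoquinoline numbering (C1, N2, C3, C4, C4a, C5–C8, C8a) is used throughout.

Step 1
Reactants: 1 1-bromo-3,5-dimethoxybenzene
Product: 2 1-(2-bromo-4,6-dimethoxyphenyl)ethan-1-one
Conditions: AcCl, AlCl3, CH2Cl2, 0 °C
Reagents that add atoms: acetyl chloride CC(=O)Cl
Why: Friedel–Crafts acylation should occur para to one methoxy group and ortho to the other (next to bromine), because the position between the two methoxy groups is less favoured, and the low temperature keeps AlCl3 from cleaving the ortho methoxy group.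

Step 2
Reactants: 2 1-(2-bromo-4,6-dimethoxyphenyl)ethan-1-one
Product: 3 2-(2-bromo-4,6-dimethoxyphenyl)-2-methyl-1,3-dioxolane
Conditions: HOCH2CH2OH, p-TsOH·H2O (cat.), toluene, reflux, azeotropic removal of water
Reagents that add atoms: ethane-1,2-diol OCCO
Why: Acid-catalysed ketalisation masks the enolisable ketone as a dioxolane that tolerates the aryllithium of the next step and is cleaved in its acid quench.

Step 3
Reactants: 3 2-(2-bromo-4,6-dimethoxyphenyl)-2-methyl-1,3-dioxolane; 4 tert-butyl (S)-4-methyl-1,2,3-oxathiazolidine-3-carboxylate 2,2-dioxide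
Product: 8 (S)-6,8-dimethoxy-1,3-dimethyl-3,4-dihydroisoquinoline, via aryllithium 5 (not isolated), via lithium sulfamate 6 (not isolated), via aminoketone hydrochloride 7 (not isolated)
Conditions: n-BuLi, THF, −78 °C; 4, −78 → 0 °C; then 4 M aq. HCl, MeOH, 50 °C; then aq. NaOH (pH 10)
Reagents that add atoms: none
Why: Bromine–lithium exchange gives aryllithium 5, which opens the cyclic sulfamidate by SN2 attack at its primary O–CH2 carbon to form C4–C4a and leave N-sulfamate 6; aqueous acid then hydrolyses the N–SO3 bond, the Boc group and the dioxolane, and the freed primary amine of 7 condenses with the ortho ketone to close ring B through the C1=N bond. The closest known reaction types are the ring opening of amino-alcohol-derived cyclic sulfamidates by aryl organometallics and the spontaneous cyclocondensation of 2-(2-aminoethyl)aryl ketones to 3,4-dihydroisoquinolines. The only ring closed is the six-membered ring B, formed by 6-exo-trig addition of nitrogen to the carbonyl carbon followed by loss of water. No new stereocentre arises; C3 comes from L-alaninol and is untouched because substitution takes place at the neighbouring CH2. The step needs attack at carbon and not at sulfur or the Boc carbonyl, which the unhindered primary C–O carbon and the low temperature should secure, and it needs the metal at C4a only, which the bromine atom fixes.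

Step 4
Reactants: 8 (S)-6,8-dimethoxy-1,3-dimethyl-3,4-dihydroisoquinoline
Product: 10 (1R,3S)-6,8-dimethoxy-1,2,3-trimethyl-1,2,3,4-tetrahydroisoquinoline, via iminium iodide 9 (not isolated)
Conditions: MeI, MeCN, rt; then NaBH4, MeOH, −78 → 0 °C
Reagents that add atoms: iodomethane CI
Why: N-Alkylation of the cyclic imine gives iminium salt 9, in which allylic strain with the N-methyl group holds the C3 methyl group pseudoaxial, so that borohydride should add to C1 from the opposite face (iminium reduction) and give the 1,3-cis (1R,3S) amine.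

Step 5
Reactants: 11 1-bromo-3-methoxy-5-methylbenzene; 12 2-methoxyfuran
Product: 16 4,5-dimethoxy-7-methylnaphthalen-1-ol, via aryllithium 13 (not isolated), via aryne 14 (not isolated), via cycloadduct 15 (not isolated)
Conditions: LiN(i-Pr)2 (LDA), 12 (4 equiv), THF, −78 °C → rt; then HCl (cat.), MeOH, rt
Reagents that add atoms: none
Why: Deprotonation between Br and OMe and loss of LiBr gives 3-methoxy-5-methylbenzyne, whose Diels–Alder reaction with 2-methoxyfuran should join the electrophilic aryne carbon remote from OMe to the nucleophilic C5 of the furan, and the acid-labile bridged ketal 15 then opens and aromatises to the 4-methoxy-1-naphthol with both methoxy groups peri.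

Step 6
Reactants: 16 4,5-dimethoxy-7-methylnaphthalen-1-ol
Product: 17 4,5-dimethoxy-7-methylnaphthalen-1-yl trifluoromethanesulfonate
Conditions: Tf2O, pyridine, CH2Cl2, 0 °C
Reagents that add atoms: trifluoromethanesulfonic anhydride O=S(=O)(OS(=O)(=O)C(F)(F)F)C(F)(F)F
Why: O-Sulfonylation of the naphthol with Tf2O and pyridine gives the aryl triflate needed as the electrophile for cross-coupling.

Step 7
Reactants: 10 (1R,3S)-6,8-dimethoxy-1,2,3-trimethyl-1,2,3,4-tetrahydroisoquinoline; 17 4,5-dimethoxy-7-methylnaphthalen-1-yl trifluoromethanesulfonate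
Product: 20 ancistrobrevine A, via aryllithium 18 (not isolated), via arylzinc chloride 19 (not isolated)
Conditions: n-BuLi, TMEDA, THF, 0 °C; ZnCl2, THF, 0 °C → rt; then 17, Pd(OAc)2 (5 mol%), SPhos (2-dicyclohexylphosphino-2′,6′-dimethoxybiphenyl, 10 mol%), THF, 65 °C
Reagents that add atoms: none
Why: Directed ortho-metalation should take place at C7, the only C–H flanked by two methoxy groups, and after transmetalation to zinc a Negishi coupling on SPhos-ligated zerovalent palladium, formed in the flask from Pd(OAc)2, should join the two hindered arenes without touching the C1 and C3 stereocentres.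

Compound list
1 | 1-bromo-3,5-dimethoxybenzene | COc1cc(Br)cc(OC)c1 | starting material
2 | 1-(2-bromo-4,6-dimethoxyphenyl)ethan-1-one | CC(=O)c1c(Br)cc(OC)cc1OC | intermediate
3 | 2-(2-bromo-4,6-dimethoxyphenyl)-2-methyl-1,3-dioxolane | CC1(OCCO1)c1c(Br)cc(OC)cc1OC | intermediate
4 | tert-butyl (S)-4-methyl-1,2,3-oxathiazolidine-3-carboxylate 2,2-dioxide (Boc sulfamidate of L-alaninol) | C[C@H]1COS(=O)(=O)N1C(=O)OC(C)(C)C | starting material
5 | [3,5-dimethoxy-2-(2-methyl-1,3-dioxolan-2-yl)phenyl]lithium | [Li]c1cc(OC)cc(OC)c1C1(C)OCCO1 | intermediate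
6 | lithium (S)-N-(tert-butoxycarbonyl)-N-{1-[3,5-dimethoxy-2-(2-methyl-1,3-dioxolan-2-yl)phenyl]propan-2-yl}sulfamate | C[C@@H](Cc1cc(OC)cc(OC)c1C1(C)OCCO1)N(C(=O)OC(C)(C)C)S(=O)(=O)[O-].[Li+] | intermediate
7 | (S)-1-[2-(2-aminopropyl)-4,6-dimethoxyphenyl]ethan-1-one hydrochloride | C[C@H](N)Cc1cc(OC)cc(OC)c1C(C)=O.Cl | intermediate
8 | (S)-6,8-dimethoxy-1,3-dimethyl-3,4-dihydroisoquinoline | CC1=N[C@@H](C)Cc2cc(OC)cc(OC)c12 | intermediate
9 | (S)-6,8-dimethoxy-1,2,3-trimethyl-3,4-dihydroisoquinolin-2-ium iodide | CC1=[N+](C)[C@@H](C)Cc2cc(OC)cc(OC)c12.[I-] | intermediate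
10 | (1R,3S)-6,8-dimethoxy-1,2,3-trimethyl-1,2,3,4-tetrahydroisoquinoline (1,3-cis) | COc1cc2c(c(OC)c1)[C@@H](C)N(C)[C@@H](C)C2 | intermediate
11 | 1-bromo-3-methoxy-5-methylbenzene | COc1cc(C)cc(Br)c1 | starting material
12 | 2-methoxyfuran | COc1ccco1 | starting material
13 | (2-bromo-6-methoxy-4-methylphenyl)lithium | [Li]c1c(Br)cc(C)cc1OC | intermediate
14 | 3-methoxy-5-methylbenzyne | COC1=CC(C)=CC#C1 | intermediate
15 | 1,8-dimethoxy-6-methyl-1,4-dihydro-1,4-epoxynaphthalene (racemic) | COc1cc(C)cc2c1C1(OC)C=CC2O1 | intermediate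
16 | 4,5-dimethoxy-7-methylnaphthalen-1-ol | COc1ccc(O)c2cc(C)cc(OC)c12 | intermediate
17 | 4,5-dimethoxy-7-methylnaphthalen-1-yl trifluoromethanesulfonate | COc1ccc(OS(=O)(=O)C(F)(F)F)c2cc(C)cc(OC)c12 | intermediate
18 | [(1R,3S)-6,8-dimethoxy-1,2,3-trimethyl-1,2,3,4-tetrahydroisoquinolin-7-yl]lithium | COc1cc2c(c(OC)c1[Li])[C@@H](C)N(C)[C@@H](C)C2 | intermediate
19 | [(1R,3S)-6,8-dimethoxy-1,2,3-trimethyl-1,2,3,4-tetrahydroisoquinolin-7-yl]zinc chloride | COc1cc2c(c(OC)c1[Zn]Cl)[C@@H](C)N(C)[C@@H](C)C2 | intermediate
20 | ancistrobrevine A, (1R,3S)-7-(4,5-dimethoxy-7-methylnaphthalen-1-yl)-6,8-dimethoxy-1,2,3-trimethyl-1,2,3,4-tetrahydroisoquinoline | COc1cc2c(c(OC)c1-c1ccc(OC)c3c(OC)cc(C)cc13)[C@@H](C)N(C)[C@@H](C)C2 | target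

Total step count: 7. Longest linear sequence: 5 (steps 1, 2, 3, 4 and 7).

Steps most likely to fail

Step 3. The aryllithium may attack the sulfamidate at sulfur or at the Boc carbonyl, or be quenched by proton transfer, before it substitutes at the CH2–O carbon. The fallback sets out from 4 and 2 and comes back at 8. It needs no ketal and replaces the hard aryllithium by a soft alkylzinc. Sulfamidate 4 is opened with NaI in acetone and the N-sulfamate hydrolysed with dilute acid to give tert-butyl (S)-(1-iodopropan-2-yl)carbamate F1. Zinc insertion (activated Zn, DMF) gives (S)-[2-(tert-butoxycarbonylamino)propyl]zinc iodide F2. Negishi coupling of F2 with bromo ketone 2 (Pd2(dba)3, SPhos, DMF, 50 °C; zerovalent palladium) gives tert-butyl (S)-[1-(2-acetyl-3,5-dimethoxyphenyl)propan-2-yl]carbamate F3. Treatment with CF3CO2H in CH2Cl2 and neutralisation removes the Boc group and lets the amine condense with the ketone to 8.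

Step 7. Transmetalation and reductive elimination at the carbon flanked by two methoxy groups may be slow, so that protonation back to 10 wins. The fallback sets out from 10 and 17, comes back at 20, and reverses the polarity of the coupling. Aryllithium 18 is quenched with I2 to give (1R,3S)-7-iodo-6,8-dimethoxy-1,2,3-trimethyl-1,2,3,4-tetrahydroisoquinoline F4. Triflate 17 is converted by Miyaura borylation (bis(pinacolato)diboron, Pd(dppf)Cl2, KOAc, dioxane, 80 °C) into 2-(4,5-dimethoxy-7-methylnaphthalen-1-yl)-4,4,5,5-tetramethyl-1,3,2-dioxaborolane F5. Suzuki–Miyaura coupling of F4 and F5 (Pd(OAc)2, SPhos, K3PO4, toluene/water, 90 °C) should give 20.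

Step 5. The cycloaddition may proceed with weak or reversed orientation, and diisopropylamine may capture the aryne. The fallback sets out from 11 and comes back at 16; it takes the orientation decision out of the cycloaddition. The same aryne is trapped with symmetrical furan to give 5-methoxy-7-methyl-1,4-dihydro-1,4-epoxynaphthalene F6. Acid (HCl, MeOH) should open the bridge at the carbon whose cation is stabilised by the ortho methoxy and para methyl groups, giving 5-methoxy-7-methylnaphthalen-1-ol F7. Oxidation with PhI(OAc)2 in MeOH places the second oxygen para to the hydroxyl group as the quinone monoketal 4,4,5-trimethoxy-7-methylnaphthalen-1(4H)-one F8. Reduction with Zn in AcOH should aromatise F8 to 16.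

Further compounds
F1 | step 3 | tert-butyl (S)-(1-iodopropan-2-yl)carbamate | C[C@@H](CI)NC(=O)OC(C)(C)C
F2 | step 3 | (S)-[2-(tert-butoxycarbonylamino)propyl]zinc iodide | C[C@@H](C[Zn]I)NC(=O)OC(C)(C)C
F3 | step 3 | tert-butyl (S)-[1-(2-acetyl-3,5-dimethoxyphenyl)propan-2-yl]carbamate | C[C@@H](Cc1cc(OC)cc(OC)c1C(C)=O)NC(=O)OC(C)(C)C
F4 | step 7 | (1R,3S)-7-iodo-6,8-dimethoxy-1,2,3-trimethyl-1,2,3,4-tetrahydroisoquinoline | COc1cc2c(c(OC)c1I)[C@@H](C)N(C)[C@@H](C)C2
F5 | step 7 | 2-(4,5-dimethoxy-7-methylnaphthalen-1-yl)-4,4,5,5-tetramethyl-1,3,2-dioxaborolane | COc1ccc(B2OC(C)(C)C(C)(C)O2)c2cc(C)cc(OC)c12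
F6 | step 5 | 5-methoxy-7-methyl-1,4-dihydro-1,4-epoxynaphthalene (racemic) | COc1cc(C)cc2c1C1C=CC2O1
F7 | step 5 | 5-methoxy-7-methylnaphthalen-1-ol | COc1cc(C)cc2c(O)cccc12
F8 | step 5 | 4,4,5-trimethoxy-7-methylnaphthalen-1(4H)-one | COc1cc(C)cc2c1C(OC)(OC)C=CC2=O
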